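**Retrosynthetic overview**
- Last bond: C4–aryl, by acid-mediated capture of the flavan-4-yl cation of a (2R,3S,4R)-flavan-3,4-diol with piceatannol (3,4-trans, at the stilbene ring position ortho to the styryl group).
- The diol comes from a (2R,3R)-trans-dihydroflavonol dibenzyl ether by debenzylation and ketone reduction.
- Key disconnection: ring C of the dihydroflavonol through its two C–O bonds (O1–C2 and C3–OH), made in one catalytic enantioselective epoxidation/6-endo epoxide-opening cascade on a 2'-hydroxychalcone; this sets C2 and C3.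
- The chalcone comes from a Claisen–Schmidt condensation of two commercial benzyl ethers; piceatannol comes from resveratrol by ortho-hydroxylation.
- Ring order: rings A and B and both stilbene rings are bought; ring C is the only ring formed (step 2); the stilbene is attached last.

In step 2 the ligand PiPr2 (1,1'-(propane-1,3-diyl)bis{2-[(2,6-diisopropylphenyl)carbamoyl]piperidine 1-oxide}, from L- or D-pipecolic acid) is used as the enantiomer that gives the (αR,βS) epoxide.

**Step 1**
Reactants: 1 1-[4-(benzyloxy)-2-hydroxyphenyl]ethan-1-one; 2 4-(benzyloxy)benzaldehyde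
Product: 3 (E)-1-[4-(benzyloxy)-2-hydroxyphenyl]-3-[4-(benzyloxy)phenyl]prop-2-en-1-one
Conditions: KOH (50% aq), EtOH, 25 °C, 48 h; then cold 1 M HCl
Reagents that add atoms: none
Why: Claisen–Schmidt aldol condensation, in which the acetophenone enolate adds to the non-enolisable aldehyde and E1cB dehydration gives the conjugated (E)-enone, the benzyl ethers and the chelated 2'-phenol being inert to aqueous KOH.

**Step 2**
Reactants: 3 (E)-1-[4-(benzyloxy)-2-hydroxyphenyl]-3-[4-(benzyloxy)phenyl]prop-2-en-1-one
Product: 5 (2R,3R)-7-(benzyloxy)-2-[4-(benzyloxy)phenyl]-3-hydroxy-2,3-dihydro-4H-chromen-4-one, via chalcone epoxide 4 (not isolated)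
Conditions: Sc(OTf)3 (10 mol%), PiPr2 (10 mol%, of the appropriate handedness), 30% aq H2O2 (1.5 equiv), THF, 0 °C, 24 h; then 35 °C, 6 h
Reagents that add atoms: hydrogen peroxide, OO
Why: Proposed new method: a chelation-gated asymmetric Algar–Flynn–Oyamada-type cascade in which the 2'-hydroxy ketone binds trivalent scandium as a six-membered O,O-chelate inside the chiral N,N'-dioxide pocket, so that (a) the enone is activated for Weitz–Scheffer conjugate addition of H2O2 to one β-face and O–O closure of the scandium enolate gives the (αR,βS)-epoxide 4, (b) the bound phenol is held away from Cβ and cannot close to the flavanone by oxa-Michael addition, and (c) the same Lewis acid then activates the epoxide for 6-endo opening by the phenol at the benzylic, p-alkoxyphenyl-stabilised Cβ with inversion, closing ring C through the O1–C2 bond to the 2,3-trans (2R,3R) product while the retained Cα–O bond fixes C3; the closest known reaction types are the N,N'-dioxide/Sc(OTf)3-catalysed epoxidation of chelating enones with H2O2 and the racemic, base-mediated Algar–Flynn–Oyamada oxidation of 2'-hydroxychalcones.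

**Step 3**
Reactants: 5 (2R,3R)-7-(benzyloxy)-2-[4-(benzyloxy)phenyl]-3-hydroxy-2,3-dihydro-4H-chromen-4-one
Product: 7 (2R,3S,4R)-2-(4-hydroxyphenyl)-3,4-dihydro-2H-chromene-3,4,7-triol, via garbanzol 6 (not isolated)
Conditions: H2 (1 atm), Pd/C (10 wt% palladium metal on carbon), THF–MeOH (1:1), 25 °C, 3 h; filter (Celite); then NaBH4 (4 equiv), 0 °C, 2 h; AcOH to pH 6
Reagents that add atoms: none
Why: Hydrogenolysis of the two benzyl aryl ethers leaves the deactivated aryl ketone, and NaBH4 carbonyl reduction by axial hydride delivery to the half-chair with equatorial 2-aryl and 3-hydroxyl groups gives the 3,4-trans (4R) benzylic alcohol without touching C2 or C3 (the C4 centre is re-set in step 5).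

**Step 4**
Reactants: 8 resveratrol
Product: 10 piceatannol, via stilbene ortho-quinone 9 (not isolated)
Conditions: IBX (1.1 equiv), MeOH, −25 °C, 1 h; then aq Na2S2O4, 0 → 25 °C
Reagents that add atoms: IBX (2-iodoxybenzoic acid), O=C1OI(=O)(O)c2ccccc12
Why: IBX ortho-oxygenation of phenols, in which the most electron-rich phenol (the 4'-hydroxyl conjugated to the alkene) ligates pentavalent iodine, oxygen is delivered intramolecularly to the ortho carbon to give ortho-quinone 9, and dithionite reduces it to the catechol without touching the (E)-alkene or the resorcinol ring.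

**Step 5**
Reactants: 7 (2R,3S,4R)-2-(4-hydroxyphenyl)-3,4-dihydro-2H-chromene-3,4,7-triol; 10 piceatannol (3 equiv)
Product: 11 (2R,3S,4S)-4-{2-[(E)-2-(3,4-dihydroxyphenyl)ethenyl]-4,6-dihydroxyphenyl}-2-(4-hydroxyphenyl)-3,4-dihydro-2H-chromene-3,7-diol
Conditions: 0.1 M aq HCl–EtOH (3:1), Ar, dark, 25 °C, 16 h; Sephadex LH-20 (EtOH)
Reagents that add atoms: none
Why: Biomimetic SN1 Friedel–Crafts alkylation (flavan-3,4-diol/phenol condensation), in which acid ionises the C4 hydroxyl, which leaves as water, to the 7-hydroxyl-stabilised benzylic cation (para-quinone methide) that is attacked by the resorcinol ring of 10 at the carbon ortho to the styryl group and para to a hydroxyl, from the face anti to the 3-hydroxyl, setting the 4S (3,4-trans, 2,4-cis) centre while excess 10 suppresses self-condensation.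

**Compound list**
1 | 1-[4-(benzyloxy)-2-hydroxyphenyl]ethan-1-one | CC(=O)c1ccc(OCc2ccccc2)cc1O | starting material
2 | 4-(benzyloxy)benzaldehyde | O=Cc1ccc(OCc2ccccc2)cc1 | starting material
3 | (E)-1-[4-(benzyloxy)-2-hydroxyphenyl]-3-[4-(benzyloxy)phenyl]prop-2-en-1-one | O=C(/C=C/c1ccc(OCc2ccccc2)cc1)c1ccc(OCc2ccccc2)cc1O | intermediate
4 | [(2R,3S)-3-[4-(benzyloxy)phenyl]oxiran-2-yl][4-(benzyloxy)-2-hydroxyphenyl]methanone (trans chalcone epoxide) | O=C(c1ccc(OCc2ccccc2)cc1O)[C@@H]1O[C@H]1c1ccc(OCc2ccccc2)cc1 | intermediate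
5 | (2R,3R)-7-(benzyloxy)-2-[4-(benzyloxy)phenyl]-3-hydroxy-2,3-dihydro-4H-chromen-4-one (2,3-trans) | c1ccccc1COc1ccc([C@H]2Oc3cc(OCc4ccccc4)ccc3C(=O)[C@@H]2O)cc1 | intermediate
6 | garbanzol, (2R,3R)-3,7-dihydroxy-2-(4-hydroxyphenyl)-2,3-dihydro-4H-chromen-4-one | Oc1ccc([C@H]2Oc3cc(O)ccc3C(=O)[C@@H]2O)cc1 | intermediate
7 | (2R,3S,4R)-2-(4-hydroxyphenyl)-3,4-dihydro-2H-chromene-3,4,7-triol (2,3-trans-3,4-trans flavan-3,4-diol) | Oc1ccc([C@H]2Oc3cc(O)ccc3[C@@H](O)[C@@H]2O)cc1 | intermediate
8 | resveratrol, (E)-5-[2-(4-hydroxyphenyl)ethenyl]benzene-1,3-diol | Oc1ccc(/C=C/c2cc(O)cc(O)c2)cc1 | starting material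
9 | (E)-4-[2-(3,5-dihydroxyphenyl)ethenyl]cyclohexa-3,5-diene-1,2-dione (stilbene ortho-quinone) | O=C1C=CC(/C=C/c2cc(O)cc(O)c2)=CC1=O | intermediate
10 | piceatannol, (E)-4-[2-(3,5-dihydroxyphenyl)ethenyl]benzene-1,2-diol | Oc1ccc(/C=C/c2cc(O)cc(O)c2)cc1O | intermediate
11 | (2R,3S,4S)-4-{2-[(E)-2-(3,4-dihydroxyphenyl)ethenyl]-4,6-dihydroxyphenyl}-2-(4-hydroxyphenyl)-3,4-dihydro-2H-chromene-3,7-diol (CNP0170061.1; 2,3-trans-3,4-trans) | Oc1ccc([C@H]2Oc3cc(O)ccc3[C@@H](c3c(O)cc(O)cc3/C=C/c3ccc(O)c(O)c3)[C@@H]2O)cc1 | target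

**Step count and risks**
Total step count: 5. Longest linear sequence: 4 (steps 1, 2, 3, 5).

Most likely to fail, first: step 2, the proposed new step. It may give low enantioselectivity, flavanone by oxa-Michael closure, or aroyl-migration and aurone-type products from the activated epoxide; 5 is expected to be crystalline, so a modest ee could be upgraded by recrystallisation. The fallback uses known chemistry, sets out from 3 and comes back at 5. The 2'-hydroxyl of 3 is alkylated (NaH, MOMCl, DMF, 0 °C) to (E)-1-[4-(benzyloxy)-2-(methoxymethoxy)phenyl]-3-[4-(benzyloxy)phenyl]prop-2-en-1-one F1. Juliá–Colonna epoxidation (poly-L-leucine, urea–H2O2, DBU, THF, 25 °C) gives [(2R,3S)-3-[4-(benzyloxy)phenyl]oxiran-2-yl][4-(benzyloxy)-2-(methoxymethoxy)phenyl]methanone F2. HCl in MeOH–THF (50 °C) removes the acetal, and the freed phenol opens the epoxide at the benzylic carbon to give 5 (trans major, C3 retained).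

Second: step 5. It may give the 3,4-cis (4β) epimer, attack at the stilbene carbon between the two hydroxyls, or self-condensation of 7.

Third: step 4. It may over-oxidise, attack the resorcinol ring, or lose ortho-quinone 9 to polymerisation. The fallback sets out from 8 and comes back at 10. Resveratrol is ortho-hydroxylated biocatalytically with E. coli whole cells expressing the two-component flavin monooxygenase HpaBC (glycerol, air, 30 °C), which hydroxylates the monophenol ring directly with O2 and never passes through the quinone (new compounds: none F0).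

**Further compounds**
F1 | step 2 | (E)-1-[4-(benzyloxy)-2-(methoxymethoxy)phenyl]-3-[4-(benzyloxy)phenyl]prop-2-en-1-one | COCOc1cc(OCc2ccccc2)ccc1C(=O)/C=C/c1ccc(OCc2ccccc2)cc1
F2 | step 2 | [(2R,3S)-3-[4-(benzyloxy)phenyl]oxiran-2-yl][4-(benzyloxy)-2-(methoxymethoxy)phenyl]methanone | COCOc1cc(OCc2ccccc2)ccc1C(=O)[C@@H]1O[C@H]1c1ccc(OCc2ccccc2)cc1
F0 | step 4 | none | none
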